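The readings come from a simulation for an exercise, and the scatter is random.

**The balance.** Write the balance of starting material first, since at 0.020 M against 0.0240 M of coupling partner it is the limiting reagent of the east flask, the flask asked about.

| setting | east | west | flask |
|---|---|---|---|
| starting material | 0.020 M | 0.030 M | 0.020 M |
| coupling partner | 0.024 M | 0.024 M | 0.0240 M |
| temperature | 25 °C | 25 °C | 25 °C |
| remark | the very flask that is asked about, followed so far | run made earlier |  |
| time |  |  | 12 h |

| run | time / min | target / % | starting material / % |
|---|---|---|---|
| east | 40.0 | 23.6 | 8.1 |
| east | 120 | 23.7 | 3.1 |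
| east | 180 | 26.2 | 1.0 |
| east | 300 | 25.3 | 1.4 |
| east | 480 | 30.1 | 0.7 |
| west | 3.00 | 9.2 | 65.4 |
| west | 6.00 | 16.1 | 49.8 |
| west | 10.0 | 20.7 | 35.4 |
| west | 12.0 | 20.5 | 34.7 |
| west | 15.0 | 24.1 | 29.3 |

(scatter of a reading: 1 percentage point)

* target, in percent of the starting material first charged, at 12 h
* the option that brings most further target ("none" if no option brings more than 2 percentage points) (delta / eta / alpha / beta / none)
* target present, with what was taken out counted in, in percent of the starting material first charged, after delta
* target present, with what was taken out counted in, in percent of the starting material first charged, after alpha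

- delta: at 12 h add coupling partner, 100% of the amount charged, then wait 25 h
- eta: at 12 h take out 90% of the target then present, then wait 25 h
- alpha: at 12 h raise the temperature by 20 K, then wait 25 h
- beta: change nothing and wait 25 h more

- target that was removed still counts
- the earlier runs do not show what temperature does; that part of a forecast is a guess
- additions bring no volume worth counting
- a reading of starting material is of its free form alone

**Question reversed.** After 480 min the east flask reads 0.7% of free starting material, so, counting one coupling partner for each starting material reacted, I reckon that it keeps 0.00414 M of partner: this is the partner reserve, c(coupling partner) charged minus c(starting material) charged times the share reacted. In my reckoning, with the charge of starting material and the temperature held, a second charge of coupling partner pays where partner is short while free starting material waits, and that asks for a reserve at zero or below. By that reckoning the east flask instead keeps 17.2% of its partner charge in reserve, so I expect delta to bring about what beta brings. The reserve tells me nothing about heating.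

**The forecast.** The forecast gives 31.5% at 12 h, 44% after delta and 68% after alpha, and it chooses alpha. It says that “delta gains little beyond waiting”, which is the direction of my reserve, though my reserve yields no such figure.

**The result.** The east flask gives 30.0% at 12 h, and the best option is alpha, which brings 39 percentage points against 1.5 points for delta and 1.6 points for beta. Delta ends at 31.6%, 12 points below the forecast, and alpha ends at 68.8%.

    starting material ⇌ intermediate A (K = 0.630, k = 0.150 min⁻¹, Ea = 95.0 kJ mol⁻¹, ΔH = −49.0 kJ mol⁻¹)
    starting material + coupling partner ⇌ intermediate B (K = 486 M⁻¹, k = 1.38 M⁻¹ min⁻¹, Ea = 51.0 kJ mol⁻¹, ΔH = −45.0 kJ mol⁻¹)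
    coupling partner + intermediate A → intermediate C (k = 0.234 M⁻¹ min⁻¹, Ea = 66.0 kJ mol⁻¹)
    coupling partner + intermediate A → target (k = 13.0 M⁻¹ min⁻¹, Ea = 58.0 kJ mol⁻¹)
    coupling partner + intermediate C → intermediate D (k = 0.0601 M⁻¹ min⁻¹, Ea = 55.0 kJ mol⁻¹)
    intermediate D ⇌ intermediate E (K = 0.780, k = 0.0302 min⁻¹, Ea = 87.0 kJ mol⁻¹, ΔH = −49.0 kJ mol⁻¹)
    starting material → decomposition product (k = 5.19 × 10⁻⁵ min⁻¹, Ea = 107 kJ mol⁻¹)
    target ⇌ isomer of the product (K = 2.10, k = 0.114 min⁻¹, Ea = 97.0 kJ mol⁻¹, ΔH = −63.0 kJ mol⁻¹)
    (constants at 25 °C)

At 720 min the isomer of the product holds 62.9% of the starting material charged to the east flask. With 0.432% of starting material free at that time, the reserve comes to 17.0% of the partner charge, and the east flask holds 17.1% of that charge free.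

**Second flask.** In the neighbour charged with 0.0060 M of coupling partner, its other charges as in the east flask, the reserve with the whole charge of starting material reacted is −0.0140 M, below zero, so by this reckoning partner falls short here. That neighbour ends at 720 min with 0.13% of its partner left, 42.0% of starting material free, 26.4% as intermediate A and 9.16% of target.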